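**Retrosynthetic overview**

1. Locants used in the text: ring A = C1 (CH–OBz), C2 (CH–OAc), C3 (CH2), C4 (C(Me)OH), C5 (O-bearing fusion carbon), C10 (Me-bearing fusion carbon); γ-lactone C5–C6(=O)–O–C9–C10; oxepine C5–O–C11(Me2)–C7=C8–C9–C10.
2. Last bonds: C1–OBz and C2–OAc (Woodward cis-hydroxylation of a C1=C2 alkene, then benzoylation), and before them the oxepine C5–O–C11 bond (capture of the C11 tertiary allyl cation of a Z-alkene by the C5 hydroxyl).
3. Key disconnection, the C4–C5 bond of ring A: ring A, the lactone carbonyl and the C5 stereocenter arise together by an intramolecular benzilic ester (α-ketol) ring contraction of a cyclohept-4-ene-1,2-dione whose C9 hydroxyl sits as a hemiketal on C6. Enabling feature: C5 is a ring-A carbon that carries an oxygen and the carboxyl carbon C6 (a tertiary α-hydroxy acid), and the ester oxygen is on C9, β to C5 through C10, so ring A plus lactone is the benzilic product of a seven-membered α-diketone bearing a β-hydroxyl.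
4. The seven-membered ring is grown from a six-membered one by an epoxy-alcohol semipinacol ring expansion (C10 enters, C9 and C10 are set), then SeO2 oxidation at C6; fragments: (S)-5-methyl-5-silyloxycyclohex-2-enone (Cu-catalysed asymmetric borylation of 3-methylcyclohex-2-enone) and an (E)-bromoenyne (propyne, IBr, 2-methylbut-3-yn-2-ol).
5. Ring order: six-membered carbocycle → seven-membered carbocycle → ring A and γ-lactone together (key step) → oxepine.

Key step: step 11

Remark: the sense of induction in steps 1 and 8 is assumed to follow the usual models, and the ligand or ketone enantiomer is chosen to match; propyne is used as its commercial solution.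

**Step 1**
Reactants: 1 3-methylcyclohex-2-en-1-one
Product: 3 (S)-3-hydroxy-3-methylcyclohexan-1-one, via tertiary pinacol boronate 2 (not isolated)
Conditions: Cu(MeCN)4PF6 (5 mol %), QuinoxP* (6 mol %, enantiomer that gives the S alcohol), LiOt-Bu (10 mol %), B2pin2, DMSO, rt; then NaBO3·4H2O, THF/H2O, rt
Reagents that add atoms: bis(pinacolato)diboron, CC1(C)OB(OC1(C)C)B1OC(C)(C)C(C)(C)O1 (boryl group of 2); sodium perborate, [Na+].[Na+].O[B-]1(O)OO[B-](O)(O)OO1 (oxygen of 3)
Why: Copper-catalysed enantioselective conjugate borylation of a β,β-disubstituted cyclic enone, in which the chiral bisphosphine–copper boryl complex selects the enone face and sets the quaternary C–B center, followed by stereoretentive C–B oxidation, should give the tertiary alcohol stereocenter that becomes C4.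

**Step 2**
Reactants: 3 (S)-3-hydroxy-3-methylcyclohexan-1-one
Product: 4 (S)-3-methyl-3-(triethylsilyloxy)cyclohexan-1-one
Conditions: Et3SiOTf, 2,6-lutidine, CH2Cl2, −78 → 0 °C
Reagents that add atoms: triethylsilyl trifluoromethanesulfonate, CC[Si](CC)(CC)OS(=O)(=O)C(F)(F)F
Why: O-Silylation of the tertiary alcohol with a silyl triflate and a hindered pyridine base protects it against retro-aldol cleavage and elimination in the enolate chemistry that follows.

**Step 3**
Reactants: 4 (S)-3-methyl-3-(triethylsilyloxy)cyclohexan-1-one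
Product: 6 (S)-5-methyl-5-(triethylsilyloxy)cyclohex-2-en-1-one, via trimethylsilyl enol ether 5 (not isolated)
Conditions: LiN(i-Pr)2, THF, −78 °C; Me3SiCl; then Pd(OAc)2 (1.05 equiv), MeCN, rt
Reagents that add atoms: chlorotrimethylsilane, C[Si](C)(C)Cl (silyl group of 5 only)
Why: Kinetic deprotonation at the less hindered α-methylene (remote from the quaternary carbon) and silylation give the less substituted silyl enol ether, which Saegusa–Ito dehydrogenation (oxo-π-allyl palladium, β-hydride elimination) should turn into the enone with the alkene at the future C1=C2.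

**Step 4**
Reactants: 7 propyne
Product: 8 (E)-2-bromo-1-iodoprop-1-ene
Conditions: IBr (1.0 equiv), CH2Cl2, −78 → −20 °C, dark
Reagents that add atoms: iodine monobromide, BrI
Why: Electrophilic anti addition of I–Br across the alkyne through an iodonium ion, with bromide opening at the methyl-substituted carbon, should give the E dihalide in which iodine (future alkynyl position) and bromine (future lithium position) are trans.

**Step 5**
Reactants: 8 (E)-2-bromo-1-iodoprop-1-ene; 9 2-methylbut-3-yn-2-ol
Product: 10 (E)-6-bromo-2-methylhept-5-en-3-yn-2-ol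
Conditions: Pd(PPh3)2Cl2 (2 mol %), CuI (4 mol %), Et3N, THF, 0 °C → rt
Reagents that add atoms: none
Why: Sonogashira coupling, with oxidative addition of palladium only into the weaker and less hindered C–I bond and retention of alkene geometry, should leave the vinyl bromide intact and trans to the new alkynyl group.

**Step 6**
Reactants: 10 (E)-6-bromo-2-methylhept-5-en-3-yn-2-ol
Product: 11 (E)-[(6-bromo-2-methylhept-5-en-3-yn-2-yl)oxy]triethylsilane
Conditions: Et3SiOTf, 2,6-lutidine, CH2Cl2, −78 → 0 °C
Reagents that add atoms: triethylsilyl trifluoromethanesulfonate, CC[Si](CC)(CC)OS(=O)(=O)C(F)(F)F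
Why: Silylation of the tertiary propargylic alcohol masks the only acidic proton before the organolithium step.

**Step 7**
Reactants: 11 (E)-[(6-bromo-2-methylhept-5-en-3-yn-2-yl)oxy]triethylsilane; 6 (S)-5-methyl-5-(triethylsilyloxy)cyclohex-2-en-1-one
Product: 13 (5S)-5-methyl-1-[(2E)-6-methyl-6-(triethylsilyloxy)hept-2-en-4-yn-2-yl]-5-(triethylsilyloxy)cyclohex-2-en-1-ol (both C1 epimers), via alkenyllithium 12 (not isolated)
Conditions: t-BuLi (2.0 equiv), Et2O, −78 °C; then 6, −78 °C; H2O
Reagents that add atoms: tert-butyllithium, [Li]C(C)(C)C (lithium of 12 only)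
Why: Bromine–lithium exchange with retention of alkene geometry and 1,2-addition of the alkenyllithium to the enone carbonyl at low temperature should give the bis-allylic tertiary alcohol; the new carbinol center forms as a mixture that does not matter because it becomes the ketone carbon C5 in step 9.

**Step 8**
Reactants: 13 tertiary dienynyl alcohol
Product: 14 (5S)-5-methyl-1-{(2R,3S)-2-methyl-3-[3-methyl-3-(triethylsilyloxy)but-1-yn-1-yl]oxiran-2-yl}-5-(triethylsilyloxy)cyclohex-2-en-1-ol (both C1 epimers)
Conditions: ent-Shi ketone (L-fructose-derived, 30 mol %), KHSO5 (as 2KHSO5·KHSO4·K2SO4), K2CO3, Bu4NHSO4, MeCN/CH2(OMe)2/aq. Na2B4O7 buffer, 0 °C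
Reagents that add atoms: potassium peroxymonosulfate, [K+].[O-]S(=O)(=O)OO
Why: Shi epoxidation (chiral dioxirane, spiro transition state) should oxidise the trisubstituted enyne alkene in preference to the cis-disubstituted ring alkene and the alkyne; the ketone enantiomer sets the (2R,3S) epoxide and the E geometry fixes the relative configuration of the future C10 and C9.

**Step 9**
Reactants: 14 epoxy alcohol
Product: 15 (2S,6S)-2-[(1S)-1-hydroxy-4-methyl-4-(triethylsilyloxy)pent-2-yn-1-yl]-2,6-dimethyl-6-(triethylsilyloxy)cyclohept-3-en-1-one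
Conditions: ZnBr2 (1.2 equiv), CH2Cl2, 0 °C → rt
Reagents that add atoms: none
Why: Semipinacol rearrangement of a 2,3-epoxy alcohol: Lewis-acid opening of the tertiary C10–O bond with anti 1,2-shift of the ring vinyl carbon (a better migrating group than the ring methylene) expands the ring from six to seven, forms the quaternary C10 with inversion and leaves C9 untouched, so both carbinol epimers of 14 converge on one ketone.

**Step 10**
Reactants: 15 cycloheptenone
Product: 17 (1S,5S,6S,8S)-6-hydroxy-1,5-dimethyl-8-[3-methyl-3-(triethylsilyloxy)but-1-yn-1-yl]-5-(triethylsilyloxy)-7-oxabicyclo[4.2.1]non-2-en-9-one, via ring-opened hydroxy diketone 16 (not isolated)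
Conditions: SeO2 (1.5 equiv), 1,4-dioxane/H2O (30:1), 90 °C
Reagents that add atoms: selenium dioxide, O=[Se]=O
Why: Riley oxidation at C6, the only enolisable α-position (C10 is quaternary), should give the non-enolisable 1,2-diketone, whose C9 hydroxyl adds at once to the distal carbonyl C6 (five-membered closure; addition to C5 would give an oxetane) to form the bridged hemiketal, its new center being fixed by the bridge.

**Step 11**
Reactants: 17 bicyclic hemiketal
Product: 18 (3S,3aS,7S,7aS)-7a-hydroxy-3a,7-dimethyl-3-[3-methyl-3-(triethylsilyloxy)but-1-yn-1-yl]-7-(triethylsilyloxy)-3a,6,7,7a-tetrahydro-2-benzofuran-1(3H)-one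
Conditions: LiOt-Bu (1.1 equiv), THF, −40 → 0 °C; then AcOH
Reagents that add atoms: none
Why: Deprotonation of the hemiketal hydroxyl gives an α-ketol alkoxide in which the ring bond from the hemiketal carbon C6 to the silyloxy-bearing quaternary carbon C4 shifts suprafacially to the neighbouring ketone carbon C5, so C6 becomes the lactone carbonyl, C5 a tertiary alkoxide, and the seven-membered carbocycle contracts to ring A. The closest known reaction type is the benzilic ester rearrangement of a cyclic 1,2-diketone with ring contraction, here with an internal alkoxide (equally an α-ketol shift of a hemiketal), driven by the conversion of a ketone into an ester. Ring A is closed by the 1,2-carbon shift itself (C4–C5 formed as C4–C6 breaks); the γ-lactone is the five-membered ring already closed in 17 by 5-exo-trig addition of the C9 hydroxyl to C6, and it persists as the hemiketal carbon becomes the ester carbonyl. The one new stereocenter, C5, is set by the O–C9 tether, which holds C6 on the face of C9 so that only the cis-fused lactone with the C5 oxygen on the methyl-bearing face can form, and C4 migrates with retention. The step needs the 1,2-shift to win over retro-aldol cleavage of the C9–C10 bond and over α-ketol isomerisation at C4; this is secured by the hemiketal being the resting state (no free C6 ketone, no free C9 alkoxide), by both α-carbons being quaternary, by lithium chelating the C6 alkoxide and the C5 carbonyl, and by the silyl ether on the C4 oxygen. Stereoelectronically the migrating C4–C6 bond is exocyclic to the hemiketal ring and lies nearly parallel to the π* orbital of the C5 ketone, which is the one-atom bridge of the bicyclo[4.2.1] skeleton.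

**Step 12**
Reactants: 18 alkynyl hydroxy lactone
Product: 19 (3S,3aS,7S,7aS)-7a-hydroxy-3a,7-dimethyl-3-[(1Z)-3-methyl-3-(triethylsilyloxy)but-1-en-1-yl]-7-(triethylsilyloxy)-3a,6,7,7a-tetrahydro-2-benzofuran-1(3H)-one
Conditions: H2 (1 atm), Pd/CaCO3 poisoned with Pb(OAc)2 (Lindlar catalyst), quinoline, EtOAc, rt
Reagents that add atoms: none
Why: Lindlar semihydrogenation adds H2 syn to the alkyne and should give the Z alkene required inside the seven-membered ether, while the hindered ring alkene is not reduced on the poisoned catalyst.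

**Step 13**
Reactants: 19 Z-alkenyl bis-silyl ether
Product: 20 (3S,3aS,7S,7aS)-7,7a-dihydroxy-3-[(1Z)-3-hydroxy-3-methylbut-1-en-1-yl]-3a,7-dimethyl-3a,6,7,7a-tetrahydro-2-benzofuran-1(3H)-one
Conditions: HF·pyridine, pyridine/THF, 0 °C → rt
Reagents that add atoms: none
Why: Fluoride-driven cleavage of both tertiary Si–O bonds under buffered conditions frees the C4 and C11 hydroxyls without touching the lactone or the alkenes.

**Step 14**
Reactants: 20 triol
Product: 21 (1S,2S,6S,7S)-2-hydroxy-2,6,10,10-tetramethyl-11,13-dioxatricyclo[5.4.2.0^1,6]trideca-4,8-dien-12-one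
Conditions: TsOH·H2O (10 mol %), 4 Å MS, CH2Cl2, 0 °C → rt
Reagents that add atoms: none
Why: Acid-catalysed dehydrative allylic etherification (cineole-type tertiary ether formation): ionisation of the tertiary allylic alcohol gives a dimethyl-substituted allyl cation that the C5 hydroxyl should capture at its tertiary terminus C11 in a seven-membered closure held together by the Z alkene, whereas attack at C8 would give a strained bridged five-membered ether and elimination to the diene is reversible.

**Step 15**
Reactants: 21 tricyclic diene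
Product: 23 (1S,2S,4S,5R,6S,7S)-2,5-dihydroxy-2,6,10,10-tetramethyl-12-oxo-11,13-dioxatricyclo[5.4.2.0^1,6]tridec-8-en-4-yl acetate, via trans iodo acetate 22 (not isolated)
Conditions: I2 (1.05 equiv), AgOAc (2.2 equiv), AcOH, rt; then AcOH/H2O, 50 °C
Reagents that add atoms: silver acetate, CC(=O)[O-].[Ag+]; water, O; iodine, [I][I] (iodine atom of 22 only)
Why: Woodward cis-hydroxylation: the iodonium ion should form on the lower face of the ring-A alkene (the upper face is screened by the axial methyls on C4 and C10), acetate opens it trans-diaxially at C2, silver-assisted neighbouring-group displacement of iodide gives the upper-face dioxolanylium ion, and its hydrolysis collapses to the axial C2 acetate and equatorial C1 hydroxyl, so both stereocenters are set cis on the upper face, while the oxepine alkene is deactivated by its two allylic oxygens.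

**Step 16**
Reactants: 23 hydroxy acetate
Product: 24 (1S,2S,4S,5R,6R,7S)-4-acetoxy-2-hydroxy-2,6,10,10-tetramethyl-12-oxo-11,13-dioxatricyclo[5.4.2.0^1,6]tridec-8-en-5-yl benzoate (target, CNP0178319.3)
Conditions: BzCl, pyridine, DMAP (cat.), CH2Cl2, 0 °C → rt
Reagents that add atoms: benzoyl chloride, O=C(Cl)c1ccccc1
Why: DMAP-catalysed acylation of the secondary equatorial C1 hydroxyl in weakly basic medium, kept cold to suppress acetyl migration, should give the target, the tertiary C4 hydroxyl being unreactive under these conditions.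

**Compound list**

1 | 3-methylcyclohex-2-en-1-one | CC1=CC(=O)CCC1 | starting material
2 | (R)-3-methyl-3-(4,4,5,5-tetramethyl-1,3,2-dioxaborolan-2-yl)cyclohexan-1-one | C1C[C@](C)(B2OC(C)(C)C(C)(C)O2)CC(=O)C1 | intermediate
3 | (S)-3-hydroxy-3-methylcyclohexan-1-one | C1C[C@](C)(O)CC(=O)C1 | intermediate
4 | (S)-3-methyl-3-(triethylsilyloxy)cyclohexan-1-one | C1C[C@](C)(O[Si](CC)(CC)CC)CC(=O)C1 | intermediate
5 | (S)-triethyl{[1-methyl-3-(trimethylsilyloxy)cyclohex-3-en-1-yl]oxy}silane | C1C[C@](C)(O[Si](CC)(CC)CC)CC(O[Si](C)(C)C)=C1 | intermediate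
6 | (S)-5-methyl-5-(triethylsilyloxy)cyclohex-2-en-1-one | C1C[C@](C)(O[Si](CC)(CC)CC)CC(=O)C=1 | intermediate
7 | propyne | CC#C | starting material
8 | (E)-2-bromo-1-iodoprop-1-ene | I/C=C(\C)Br | intermediate
9 | 2-methylbut-3-yn-2-ol | CC(C)(O)C#C | starting material
10 | (E)-6-bromo-2-methylhept-5-en-3-yn-2-ol | CC(C)(O)C#C/C=C(\C)Br | intermediate
11 | (E)-[(6-bromo-2-methylhept-5-en-3-yn-2-yl)oxy]triethylsilane | CC(C)(O[Si](CC)(CC)CC)C#C/C=C(\C)Br | intermediate
12 | [6-methyl-6-(triethylsilyloxy)hept-2-en-4-yn-2-yl]lithium, lithium trans to the alkynyl group (Z by the sequence rules) | CC(C)(O[Si](CC)(CC)CC)C#C/C=C(\C)[Li] | intermediate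
13 | (5S)-5-methyl-1-[(2E)-6-methyl-6-(triethylsilyloxy)hept-2-en-4-yn-2-yl]-5-(triethylsilyloxy)cyclohex-2-en-1-ol, both C1 epimers | C1C[C@](C)(O[Si](CC)(CC)CC)CC(O)(C=1)/C(C)=C/C#CC(C)(C)O[Si](CC)(CC)CC | intermediate
14 | (5S)-5-methyl-1-{(2R,3S)-2-methyl-3-[3-methyl-3-(triethylsilyloxy)but-1-yn-1-yl]oxiran-2-yl}-5-(triethylsilyloxy)cyclohex-2-en-1-ol, both C1 epimers | C1C[C@](C)(O[Si](CC)(CC)CC)CC(O)(C=1)[C@]1(C)O[C@H]1C#CC(C)(C)O[Si](CC)(CC)CC | intermediate
15 | (2S,6S)-2-[(1S)-1-hydroxy-4-methyl-4-(triethylsilyloxy)pent-2-yn-1-yl]-2,6-dimethyl-6-(triethylsilyloxy)cyclohept-3-en-1-one | C1C[C@](C)(O[Si](CC)(CC)CC)CC(=O)[C@@]([C@@H](O)C#CC(C)(C)O[Si](CC)(CC)CC)(C)C=1 | intermediate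
16 | (3S,7S)-3-[(1S)-1-hydroxy-4-methyl-4-(triethylsilyloxy)pent-2-yn-1-yl]-3,7-dimethyl-7-(triethylsilyloxy)cyclohept-4-ene-1,2-dione | C1C[C@](C)(O[Si](CC)(CC)CC)C(=O)C(=O)[C@@]([C@@H](O)C#CC(C)(C)O[Si](CC)(CC)CC)(C)C=1 | intermediate
17 | (1S,5S,6S,8S)-6-hydroxy-1,5-dimethyl-8-[3-methyl-3-(triethylsilyloxy)but-1-yn-1-yl]-5-(triethylsilyloxy)-7-oxabicyclo[4.2.1]non-2-en-9-one | C1C[C@](C)(O[Si](CC)(CC)CC)[C@]2(O)O[C@@H](C#CC(C)(C)O[Si](CC)(CC)CC)[C@](C)(C=1)C2=O | intermediate
18 | (3S,3aS,7S,7aS)-7a-hydroxy-3a,7-dimethyl-3-[3-methyl-3-(triethylsilyloxy)but-1-yn-1-yl]-7-(triethylsilyloxy)-3a,6,7,7a-tetrahydro-2-benzofuran-1(3H)-one | C1C[C@](C)(O[Si](CC)(CC)CC)[C@]2(O)C(=O)O[C@@H](C#CC(C)(C)O[Si](CC)(CC)CC)[C@]2(C)C=1 | intermediate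
19 | (3S,3aS,7S,7aS)-7a-hydroxy-3a,7-dimethyl-3-[(1Z)-3-methyl-3-(triethylsilyloxy)but-1-en-1-yl]-7-(triethylsilyloxy)-3a,6,7,7a-tetrahydro-2-benzofuran-1(3H)-one | C1C[C@](C)(O[Si](CC)(CC)CC)[C@]2(O)C(=O)O[C@@H](/C=C\C(C)(C)O[Si](CC)(CC)CC)[C@]2(C)C=1 | intermediate
20 | (3S,3aS,7S,7aS)-7,7a-dihydroxy-3-[(1Z)-3-hydroxy-3-methylbut-1-en-1-yl]-3a,7-dimethyl-3a,6,7,7a-tetrahydro-2-benzofuran-1(3H)-one | C1C[C@](C)(O)[C@]2(O)C(=O)O[C@@H](/C=C\C(C)(C)O)[C@]2(C)C=1 | intermediate
21 | (1S,2S,6S,7S)-2-hydroxy-2,6,10,10-tetramethyl-11,13-dioxatricyclo[5.4.2.0^1,6]trideca-4,8-dien-12-one | C1C[C@](C)(O)[C@]23OC(C)(C)C=C[C@H](OC2=O)[C@]3(C)C=1 | intermediate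
22 | (1S,2S,4S,5S,6S,7S)-2-hydroxy-5-iodo-2,6,10,10-tetramethyl-12-oxo-11,13-dioxatricyclo[5.4.2.0^1,6]tridec-8-en-4-yl acetate (acetate on the upper face, iodide on the lower face) | CC(=O)O[C@H]1C[C@](C)(O)[C@]23OC(C)(C)C=C[C@H](OC2=O)[C@]3(C)[C@@H]1I | intermediate
23 | (1S,2S,4S,5R,6S,7S)-2,5-dihydroxy-2,6,10,10-tetramethyl-12-oxo-11,13-dioxatricyclo[5.4.2.0^1,6]tridec-8-en-4-yl acetate | CC(=O)O[C@H]1C[C@](C)(O)[C@]23OC(C)(C)C=C[C@H](OC2=O)[C@]3(C)[C@H]1O | intermediate
24 | (1S,2S,4S,5R,6R,7S)-4-acetoxy-2-hydroxy-2,6,10,10-tetramethyl-12-oxo-11,13-dioxatricyclo[5.4.2.0^1,6]tridec-8-en-5-yl benzoate (CNP0178319.3) | CC(=O)O[C@H]1C[C@](C)(O)[C@]23OC(C)(C)C=C[C@H](OC2=O)[C@]3(C)[C@H]1OC(=O)c1ccccc1 | target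

**Step count and risks**

Total step count: 16 (13 in the main chain from 1, 3 for the bromoenyne 11).
Longest linear sequence: 13 steps (steps 1–3 and 7–16).

Three steps most likely to fail:

1. Step 15 (Woodward cis-hydroxylation). What may go wrong: the iodonium ion may form and be opened on the upper face or on the oxepine alkene (poor facial and site selectivity), the neighbouring-group displacement at the neopentyl C1 may be diverted into skeletal rearrangement, and the allylic tertiary ether may ionise in warm aqueous acetic acid. Fallback (osmylation directed by the free C5 hydroxyl, before the oxepine is closed): setting out from 18, stoichiometric OsO4 with TMEDA in CH2Cl2 at −78 °C and reductive work-up should give the upper-face cis-diol F1 by hydrogen-bond delivery from the C5 hydroxyl. Selective acetylation of the less hindered C2 hydroxyl (Ac2O, 2,4,6-collidine, −20 °C) should give the mono-acetate F2, and benzoylation of the neopentyl C1 hydroxyl (BzCl, pyridine, DMAP) the acetate benzoate F3. Lindlar semihydrogenation then gives the Z alkene F4 and HF·pyridine the desilylated diol F5, and TsOH-catalysed cycloetherification as in step 14 comes back to the route at 24.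

2. Step 10 (SeO2 oxidation). What may go wrong: competing allylic oxidation at C3, loss of the silyl ethers or β-elimination of the C4 silyloxy group at 90 °C, and over-oxidation. Fallback (Rubottom oxidation, then acyloin oxidation): setting out from 15, Me3SiOTf and Et3N in CH2Cl2 should give the bis-silylated enol ether F6 without forming a free alkoxide. Dimethyldioxirane in acetone at −40 °C followed by citric acid in MeOH should give the α-hydroxy ketone F7. Cu(OAc)2 in MeOH/AcOH, which oxidises α-ketols but not the isolated secondary alcohol, then gives the diketone, which closes to the hemiketal and comes back to the route at 17.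

3. Step 11 (key ring contraction). What may go wrong: ring opening of the hemiketal alkoxide and retro-aldol cleavage of the C9–C10 bond (loss of both stereocenters) may compete with the 1,2-shift. Fallback (untethered benzilic acid rearrangement with the C9 oxygen blocked): setting out from 15, Et3SiOTf and 2,6-lutidine give the tris-silyl ketone F8 and SeO2 in dioxane the non-enolisable diketone F9. Ba(OH)2 in aqueous dioxane followed by acidification should give the ring-contracted α-hydroxy acid F10 by the classical benzilic acid rearrangement, which delivers the same constitution whichever carbonyl is attacked. PPTS in MeOH then removes the secondary silyl ether selectively, and the epimer with the carboxyl cis to the C9 oxygen lactonises, coming back to the route at 18.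

**Further compounds**

F1 | step 15 | 4,5-cis-diol of 18 (4,5,7a-trihydroxy lactone, both new hydroxyls on the face of the 3a-methyl group) | O[C@H]1C[C@](C)(O[Si](CC)(CC)CC)[C@]2(O)C(=O)O[C@@H](C#CC(C)(C)O[Si](CC)(CC)CC)[C@]2(C)[C@H]1O
F2 | step 15 | 5-acetate of F1 | CC(=O)O[C@H]1C[C@](C)(O[Si](CC)(CC)CC)[C@]2(O)C(=O)O[C@@H](C#CC(C)(C)O[Si](CC)(CC)CC)[C@]2(C)[C@H]1O
F3 | step 15 | 5-acetate 4-benzoate of F1 | CC(=O)O[C@H]1C[C@](C)(O[Si](CC)(CC)CC)[C@]2(O)C(=O)O[C@@H](C#CC(C)(C)O[Si](CC)(CC)CC)[C@]2(C)[C@H]1OC(=O)c1ccccc1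
F4 | step 15 | Z-alkene from F3 | CC(=O)O[C@H]1C[C@](C)(O[Si](CC)(CC)CC)[C@]2(O)C(=O)O[C@@H](/C=C\C(C)(C)O[Si](CC)(CC)CC)[C@]2(C)[C@H]1OC(=O)c1ccccc1
F5 | step 15 | bis-desilylated F4 (triol acetate benzoate) | CC(=O)O[C@H]1C[C@](C)(O)[C@]2(O)C(=O)O[C@@H](/C=C\C(C)(C)O)[C@]2(C)[C@H]1OC(=O)c1ccccc1
F6 | step 10 | bis(trimethylsilyl) derivative of 15 (silyl enol ether toward the ring methylene and silyl ether of the secondary alcohol) | C1C[C@](C)(O[Si](CC)(CC)CC)C=C(O[Si](C)(C)C)[C@@]([C@@H](O[Si](C)(C)C)C#CC(C)(C)O[Si](CC)(CC)CC)(C)C=1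
F7 | step 10 | 7-hydroxy derivative of 15 (α-hydroxy ketone, both epimers) | C1C[C@](C)(O[Si](CC)(CC)CC)C(O)C(=O)[C@@]([C@@H](O)C#CC(C)(C)O[Si](CC)(CC)CC)(C)C=1
F8 | step 11 | triethylsilyl ether of 15 at the secondary alcohol | C1C[C@](C)(O[Si](CC)(CC)CC)CC(=O)[C@@]([C@@H](O[Si](CC)(CC)CC)C#CC(C)(C)O[Si](CC)(CC)CC)(C)C=1
F9 | step 11 | triethylsilyl ether of 16 at the secondary alcohol | C1C[C@](C)(O[Si](CC)(CC)CC)C(=O)C(=O)[C@@]([C@@H](O[Si](CC)(CC)CC)C#CC(C)(C)O[Si](CC)(CC)CC)(C)C=1
F10 | step 11 | 1-hydroxy-2,6-dimethyl-2-[(1S)-4-methyl-1,4-bis(triethylsilyloxy)pent-2-yn-1-yl]-6-(triethylsilyloxy)cyclohex-3-ene-1-carboxylic acid (carboxyl cis to the side chain) | C1C[C@](C)(O[Si](CC)(CC)CC)[C@](O)(C(=O)O)[C@@]([C@@H](O[Si](CC)(CC)CC)C#CC(C)(C)O[Si](CC)(CC)CC)(C)C=1
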